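By 3.00 d the alpha run had stopped climbing, and I wanted to know what its plateau was worth for the new flasks. Their charges, the earlier readings and the questions stand here.

the same everywhere: left-handed substrate 20 mM; right-handed substrate 20 mM; precatalyst 100 µM
- alpha: partner 17 mM; run made earlier
- theta: partner 220 mM; run made earlier
- red: partner 12.0 mM; time 3.0 d
- teal: partner 20.0 mM; time 3.0 d
- green: partner 40.0 mM; time 3.0 d
- violet: partner 80.0 mM; time 3.0 d
- grey: partner 200 mM; time 3.0 d

| alpha: time / d | alpha: left-handed product / % | theta: time / d | theta: left-handed product / % |
|---|---|---|---|
| 0.417 | 22.8 | 0.250 | 51.2 |
| 1.04 | 31.1 | 0.500 | 51.7 |
| 2.08 | 34.0 | 1.25 | 51.1 |
| 3.00 | 34.4 | 3.00 | 52.4 |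

(readings scatter by 0.5 percentage points)

- partner is single-handed; left-handed substrate and right-handed substrate are mirror images of each other, charged as a racemate, each of them at the stated concentration
- the numbers in the tables scatter by 0.5 percentage points (one standard deviation)
- on the list of suspects stand: partner + left-handed substrate -> left-handed product; partner + right-handed substrate -> right-handed product; left-handed substrate + racemization catalyst <-> right-handed substrate + racemization catalyst; 2 racemization catalyst <-> resting dimer; partner + precatalyst -> racemization catalyst + spent reagent
- "hardly changes" means that all values lie within two and a half points (for a concentration: within two and a half percent of the largest)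
- the handed part of partner does not stay in what it makes, so the products of the two hands are mirror images too

- amount of left-handed product at the end, in percent of the left-handed substrate and right-handed substrate together charged for red, teal, green, violet, grey, in this order
- the shape of the row from first to last (hardly changes / falls all the way / falls, then rises / rises all the way / rises, then falls)

I read the two tables against each other, first row to first row. Theta stood at 51.2 % after 0.250 d, while alpha stood at 22.8 % after a longer 0.417 d, so theta had gone further. The runs differ in their partner charge, and both substrates react with partner, so I took partner as the concentration to follow.

Then I read the last rows. Theta's partner was 5.50 times the substrates charged, and its four readings average 51.6 %, just above the left-handed half of the charge. Alpha's partner was a fraction 0.425 of the substrates, and alpha ended lower, at 34.4 %.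

I assumed that alpha had turned over its partner charge. That gives 80.9 %, which I call the left-handed share: the fraction of the charged partner that ends as left-handed product.

In red and teal I treated partner as the limiting reagent, at fractions 0.300 and 0.500 of the substrates. Multiplying by the share gave me 24.3 % for red and 40.5 % for teal.

For green the same multiplication gives 80.9 %, above the left-handed half of the charge, and anything over that half has to pass through racemization, which takes time. For grey I expected about theta's 51.6 %. I expected green and violet, with less partner than grey, to react more slowly and so to give racemization longer, which would put both above grey and make the row rise, then fall.

The forecast gave 24.9 %, 39.7 %, 55.8 %, 55.4 % and 51.9 %, shape rises, then falls, saying “Below 1 equivalent, partner limits the yield”.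

The flasks gave 25.1 %, 39.7 %, 57.3 %, 56.2 % and 52.2 %, shape rises, then falls.

    partner + left-handed substrate → left-handed product (k = 5.90 L mol⁻¹ h⁻¹)
    partner + right-handed substrate → right-handed product (k = 0.870 L mol⁻¹ h⁻¹)
    left-handed substrate + racemization catalyst ⇌ right-handed substrate + racemization catalyst, rate k3*[racemization catalyst]*[left-handed substrate] forward; the back reaction follows from the equilibrium constant (k = 1700 L mol⁻¹ h⁻¹)
    2 racemization catalyst ⇌ resting dimer, settled at all times (K = 1.30 × 10⁶ L mol⁻¹)
    partner + precatalyst → racemization catalyst + spent reagent (k = 1.30 L mol⁻¹ h⁻¹)

In red, the largest effect I can show was the using up of partner: with partner held at its charge, the left-handed product reached 57.0 % instead of 25.1 %. Red ended with 0.207 % of its partner, and left-handed product stood at 83.7 % of the partner charge, beside alpha's 80.9 %. Teal ended with 1.37 % of its partner, and its left-handed product stood at 79.4 % of the partner charge.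

All runs are calculated with made-up constants.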